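Assumption: CIP analysis of the given SMILES gives 5R at the butenolide carbon and 2S at the chromene carbon, and these are the configurations built here. Protecting-group and metal reagents are listed as reagents; carbon building blocks are numbered.

## Retrosynthetic overview

1. The last C–C bond is a C(sp3)–C(sp2) Negishi coupling between chromene alkyl iodide 15 and butenolide (E)-vinyl iodide 28, followed by phenol desilylation.
2. Chromene 15: the pyran ring is closed by Au(I) 6-endo hydroarylation of a tertiary aryl propargyl ether, so the C2–O bond is never broken. The ether comes from SNAr of (S)-tertiary propargylic alcohol 6, made by catalytic Sharpless epoxidation of achiral allylic alcohol 3 and epoxy-chloride fragmentation.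
3. Butenolide 28: an α-phenylthio acid dianion opens (R)-epoxide 22, then lactonisation and sulfoxide elimination. The carbinol centre comes from ketoreductase reduction of ethyl 4-chloroacetoacetate; the (E)-vinyl iodide from Zr-catalysed carboalumination.
4. Ring order: pyran ring (fragment A) and butenolide ring (fragment B) are each formed before the union; no ring is formed afterwards.

## Fragment A: chromene iodide 15

**Step 1**
Reactants: 1, but-3-yn-1-ol
Product: 2, 1-[(but-3-yn-1-yloxy)methyl]-4-methoxybenzene (PMB ether)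
Conditions: NaH, PMBCl, TBAI (cat.), THF/DMF, 0 °C → rt
Reagents that add atoms: 4-methoxybenzyl chloride, COc1ccc(CCl)cc1
Why: Williamson etherification; the PMB ether tolerates every basic, hydride and peracid step up to step 10.

**Step 2**
Reactants: 2
Product: 3, (2E)-5-[(4-methoxybenzyl)oxy]-3-methylpent-2-en-1-ol
Conditions: Me3Al, Cp2ZrCl2 (0.25 equiv), CH2Cl2, 0 °C → rt; evaporate; n-BuLi, THF, −78 °C; (CH2O)n, → rt
Reagents that add atoms: trimethylaluminium, C[Al](C)C; paraformaldehyde, C=O
Why: Negishi Zr-catalysed syn-carboalumination gives the (E)-2-methylalkenylalane regioselectively, and its ate complex is hydroxymethylated with retention of geometry.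

**Step 3**
Reactants: 3
Product: 4, [(2S,3S)-3-{2-[(4-methoxybenzyl)oxy]ethyl}-3-methyloxiran-2-yl]methanol
Conditions: Ti(OiPr)4 (10 mol%), L-(+)-DET (12 mol%), TBHP, 4 Å MS, CH2Cl2, −20 °C
Reagents that add atoms: tert-butyl hydroperoxide, CC(C)(C)OO
Why: Catalytic Sharpless asymmetric epoxidation; L-(+)-tartrate gives the (2S,3S)-epoxide as with geraniol, and C3 of this epoxide becomes C2 of the chromene.

**Step 4**
Reactants: 4
Product: 5, (2R,3S)-2-(chloromethyl)-3-{2-[(4-methoxybenzyl)oxy]ethyl}-3-methyloxirane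
Conditions: PPh3, CCl4, NaHCO3, reflux
Reagents that add atoms: carbon tetrachloride, ClC(Cl)(Cl)Cl
Why: Appel chlorination of the primary alcohol under buffered conditions leaves the epoxide and both stereocentres untouched (the C2 descriptor changes only because of CIP priorities).

**Step 5**
Reactants: 5
Product: 6, (3S)-5-[(4-methoxybenzyl)oxy]-3-methylpent-1-yn-3-ol
Conditions: LDA (4 equiv), THF, −40 °C → 0 °C; NH4Cl
Reagents that add atoms: none
Why: Base-induced epoxy-chloride fragmentation (Yadav double elimination) cleaves only the C2–O bond, so the tertiary C3–O stereocentre is kept.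

**Step 6**
Reactants: 6; 7, 4-fluoro-3-methylbenzonitrile
Product: 8, 4-{[(3S)-5-[(4-methoxybenzyl)oxy]-3-methylpent-1-yn-3-yl]oxy}-3-methylbenzonitrile
Conditions: KHMDS (1.05 equiv), THF, 0 °C; then 7, rt → 50 °C
Reagents that add atoms: none beyond reactant 7, N#Cc1ccc(F)c(C)c1
Why: SNAr of the tertiary potassium alkoxide on the para-cyano-activated aryl fluoride forms the aryl ether through oxygen, so the carbinol configuration is retained.

**Step 7**
Reactants: 8
Product: 9, 4-{[(3S)-5-[(4-methoxybenzyl)oxy]-3-methylpent-1-yn-3-yl]oxy}-3-methylbenzaldehyde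
Conditions: DIBAL-H, CH2Cl2, −78 °C; Rochelle salt, then dilute aq. acid
Reagents that add atoms: water, O
Why: Partial reduction of the aryl nitrile to the aldimine and hydrolysis gives the aldehyde; ether, alkyne and PMB are inert at −78 °C.

**Step 8**
Reactants: 9
Product: 10, 4-{[(3S)-5-[(4-methoxybenzyl)oxy]-3-methylpent-1-yn-3-yl]oxy}-3-methylphenol
Conditions: mCPBA, NaHCO3, CH2Cl2, 0 °C → rt; Na2S2O3 wash; then K2CO3, MeOH, rt
Reagents that add atoms: mCPBA, OOC(=O)c1cccc(Cl)c1
Why: Baeyer–Villiger (Dakin-type) oxidation of the electron-rich para-alkoxybenzaldehyde gives the aryl formate, which is methanolysed to the phenol; it is done here because no electron-rich alkene is yet present.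

**Step 9**
Reactants: 10
Product: 11, triisopropyl(4-{[(3S)-5-[(4-methoxybenzyl)oxy]-3-methylpent-1-yn-3-yl]oxy}-3-methylphenoxy)silane
Conditions: TIPSCl, imidazole, DMF, rt
Reagents that add atoms: triisopropylsilyl chloride, CC(C)[Si](Cl)(C(C)C)C(C)C
Why: Silylation of the phenol protects it from DDQ, organozinc and Pd chemistry, and it can be removed at the end with buffered fluoride.

**Step 10**
Reactants: 11
Product: 12, (3S)-3-methyl-3-{2-methyl-4-[(triisopropylsilyl)oxy]phenoxy}pent-4-yn-1-ol
Conditions: DDQ, CH2Cl2/pH 7 buffer, 0 °C → rt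
Reagents that add atoms: none
Why: Oxidative PMB cleavage is done before gold catalysis because a PMB ether oxygen would attack the Au-activated alkyne.

**Step 11**
Reactants: 12
Product: 13, (3S)-3-methyl-3-{2-methyl-4-[(triisopropylsilyl)oxy]phenoxy}pent-4-yn-1-yl 4-methylbenzenesulfonate
Conditions: TsCl, Et3N, DMAP (cat.), CH2Cl2, 0 °C → rt
Reagents that add atoms: tosyl chloride, Cc1ccc(S(Cl)(=O)=O)cc1
Why: Sulfonylation makes the side-chain oxygen non-nucleophilic (no 5-exo attack on the alkyne in step 12) and pre-activates it for iodide displacement.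

**Step 12**
Reactants: 13
Product: 14, 2-{(2S)-2,8-dimethyl-6-[(triisopropylsilyl)oxy]-2H-chromen-2-yl}ethyl 4-methylbenzenesulfonate
Conditions: [JohnPhosAu(MeCN)]SbF6 (3 mol%), dry CH2Cl2, rt, dark
Reagents that add atoms: none
Why: Au(I)-catalysed 6-endo-dig intramolecular hydroarylation at the only free ortho position closes the pyran ring at rt without cleaving the C2–O bond, which a thermal propargyl Claisen would do via an achiral o-quinone methide.

**Step 13**
Reactants: 14
Product: 15, {[(2S)-2-(2-iodoethyl)-2,8-dimethyl-2H-chromen-6-yl]oxy}triisopropylsilane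
Conditions: NaI, acetone, 55 °C, amber glassware
Reagents that add atoms: sodium iodide, [Na+].[I-]
Why: Finkelstein SN2 displacement of the unhindered primary tosylate; the quaternary stereocentre is not involved.

## Fragment B: butenolide vinyl iodide 28

**Step 14**
Reactants: 16, ethyl 4-chloro-3-oxobutanoate
Product: 17, ethyl (3R)-4-chloro-3-hydroxybutanoate
Conditions: (R)-selective ketoreductase (KRED), NADP+ (cat.), glucose, glucose dehydrogenase, phosphate buffer pH 6.5/BuOAc, 30 °C, pH-stat
Reagents that add atoms: none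
Why: Ketoreductase-catalysed enantioselective carbonyl reduction with cofactor recycling, a very well-established biocatalytic reduction, sets the future butenolide C5 stereocentre in >99% ee.

**Step 15**
Reactants: 17
Product: 18, ethyl (3R)-3-[(tert-butyldimethylsilyl)oxy]-4-chlorobutanoate
Conditions: TBSCl, imidazole, DMF, rt
Reagents that add atoms: TBSCl, CC(C)(C)[Si](C)(C)Cl
Why: Silylation blocks the β-hydroxyl so the derived aldehyde does not eliminate or cyclise.

**Step 16**
Reactants: 18
Product: 19, (3R)-3-[(tert-butyldimethylsilyl)oxy]-4-chlorobutanal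
Conditions: DIBAL-H (1.05 equiv), CH2Cl2, −78 °C
Reagents that add atoms: none
Why: Low-temperature partial reduction of the ester stops at the aldehyde via the stable tetrahedral aluminate.

**Step 17**
Reactants: 19
Product: 20, tert-butyl{[(2R)-1-chloropent-4-yn-2-yl]oxy}dimethylsilane
Conditions: Ohira–Bestmann reagent, K2CO3, MeOH, 0 °C → rt
Reagents that add atoms: dimethyl (1-diazo-2-oxopropyl)phosphonate, COP(=O)(OC)C(=[N+]=[N-])C(C)=O
Why: Seyferth–Gilbert (Ohira–Bestmann) homologation converts the aldehyde into the terminal alkyne under mild base without touching the silyloxy stereocentre.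

**Step 18**
Reactants: 20
Product: 21, tert-butyl{[(2R,4E)-1-chloro-5-iodo-4-methylpent-4-en-2-yl]oxy}dimethylsilane
Conditions: Me3Al, Cp2ZrCl2, CH2Cl2, 0 °C → rt; then I2, THF, −30 °C
Reagents that add atoms: trimethylaluminium, C[Al](C)C; iodine, II
Why: Negishi syn-carboalumination followed by iodinolysis with retention gives the (E)-2-methylvinyl iodide, fixing the trisubstituted alkene geometry of the target.

**Step 19**
Reactants: 21
Product: 22, (2R)-2-[(2E)-3-iodo-2-methylprop-2-en-1-yl]oxirane
Conditions: TBAF, THF, 0 °C → rt; then K2CO3, MeOH, rt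
Reagents that add atoms: none
Why: Desilylation and intramolecular Williamson closure of the chlorohydrin occur at the CH2Cl carbon, so the carbinol stereocentre is retained.

**Step 20**
Reactants: 23, (phenylsulfanyl)acetic acid; 24, 5-bromo-2-methylpent-2-ene
Product: 25, 6-methyl-2-(phenylsulfanyl)hept-5-enoic acid (racemic)
Conditions: LDA (2.2 equiv), THF, 0 °C; then 24, DMPU, 0 °C → rt
Reagents that add atoms: none beyond reactants
Why: C-alkylation of the sulfur-stabilised carboxylate dianion installs the homoprenyl chain; the racemic α-centre is irrelevant because it becomes sp2 in step 23.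

**Step 21**
Reactants: 25; 22
Product: 26, (5R)-5-[(2E)-3-iodo-2-methylprop-2-en-1-yl]-3-(4-methylpent-3-en-1-yl)-3-(phenylsulfanyl)oxolan-2-one (C3 epimers)
Conditions: LDA (2.1 equiv), THF, −78 → 0 °C; 22, rt; 1 M HCl; then PPTS (cat.), toluene, 50 °C
Reagents that add atoms: none beyond reactants
Why: The acid dianion opens the terminal epoxide at the CH2 carbon and the γ-hydroxy acid lactonises through the retained C–O bond, so C5 stays R.

**Step 22**
Reactants: 26
Product: 27, (5R)-5-[(2E)-3-iodo-2-methylprop-2-en-1-yl]-3-(4-methylpent-3-en-1-yl)-3-(phenylsulfinyl)oxolan-2-one (diastereomer mixture)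
Conditions: NaIO4, MeOH/H2O, 0 °C → rt
Reagents that add atoms: sodium periodate, [Na+].[O-]I(=O)(=O)=O
Why: Periodate oxidises the sulfide to the sulfoxide without epoxidising the trisubstituted alkenes or affecting the vinyl iodide.

**Step 23**
Reactants: 27
Product: 28, (5R)-5-[(2E)-3-iodo-2-methylprop-2-en-1-yl]-3-(4-methylpent-3-en-1-yl)furan-2(5H)-one
Conditions: toluene, CaCO3, P(OMe)3, 110 °C
Reagents that add atoms: none
Why: Thermal sulfoxide syn-elimination toward the ring CH2 gives the endocyclic α-alkyl butenolide under neutral conditions that cannot epimerise C5.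

## Union and endgame

**Step 24**
Reactants: 15; 28
Product: 29, (5R)-5-[(2E)-5-{(2S)-2,8-dimethyl-6-[(triisopropylsilyl)oxy]-2H-chromen-2-yl}-2-methylpent-2-en-1-yl]-3-(4-methylpent-3-en-1-yl)furan-2(5H)-one
Conditions: 15, Zn dust (TMSCl/BrCH2CH2Br-activated), LiCl, THF, 40 °C (alkylzinc iodide in situ); then 28, PdCl2(dppf) (5 mol%), THF/DMA, rt, dark
Reagents that add atoms: none
Why: Negishi sp3–sp2 coupling proceeds with retention of the (E)-alkene geometry under non-basic conditions, which the butenolide, chromene and aryl silyl ether tolerate.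

**Step 25**
Reactants: 29
Product: 30, tuberatolide B, (5R)-5-{(2E)-5-[(2S)-6-hydroxy-2,8-dimethyl-2H-chromen-2-yl]-2-methylpent-2-en-1-yl}-3-(4-methylpent-3-en-1-yl)furan-2(5H)-one
Conditions: TBAF, AcOH (1:1), THF, 0 °C
Reagents that add atoms: none
Why: Acetic acid-buffered fluoride cleaves the aryl silyl ether in minutes without generating base strong enough to deprotonate the butenolide γ-position.

## Compound list

1 | but-3-yn-1-ol | C#CCCO | starting material
2 | 1-[(but-3-yn-1-yloxy)methyl]-4-methoxybenzene | C#CCCOCc1ccc(OC)cc1 | intermediate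
3 | (2E)-5-[(4-methoxybenzyl)oxy]-3-methylpent-2-en-1-ol | OC/C=C(\C)CCOCc1ccc(OC)cc1 | intermediate
4 | [(2S,3S)-3-{2-[(4-methoxybenzyl)oxy]ethyl}-3-methyloxiran-2-yl]methanol | OC[C@@H]1O[C@@]1(C)CCOCc2ccc(OC)cc2 | intermediate
5 | (2R,3S)-2-(chloromethyl)-3-{2-[(4-methoxybenzyl)oxy]ethyl}-3-methyloxirane | ClC[C@@H]1O[C@@]1(C)CCOCc2ccc(OC)cc2 | intermediate
6 | (3S)-5-[(4-methoxybenzyl)oxy]-3-methylpent-1-yn-3-ol | C#C[C@](O)(C)CCOCc1ccc(OC)cc1 | intermediate
7 | 4-fluoro-3-methylbenzonitrile | N#Cc1ccc(F)c(C)c1 | starting material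
8 | 4-{[(3S)-5-[(4-methoxybenzyl)oxy]-3-methylpent-1-yn-3-yl]oxy}-3-methylbenzonitrile | C#C[C@](Oc1ccc(C#N)cc1C)(C)CCOCc2ccc(OC)cc2 | intermediate
9 | 4-{[(3S)-5-[(4-methoxybenzyl)oxy]-3-methylpent-1-yn-3-yl]oxy}-3-methylbenzaldehyde | C#C[C@](Oc1ccc(C=O)cc1C)(C)CCOCc2ccc(OC)cc2 | intermediate
10 | 4-{[(3S)-5-[(4-methoxybenzyl)oxy]-3-methylpent-1-yn-3-yl]oxy}-3-methylphenol | C#C[C@](Oc1ccc(O)cc1C)(C)CCOCc2ccc(OC)cc2 | intermediate
11 | triisopropyl(4-{[(3S)-5-[(4-methoxybenzyl)oxy]-3-methylpent-1-yn-3-yl]oxy}-3-methylphenoxy)silane | C#C[C@](Oc1ccc(O[Si](C(C)C)(C(C)C)C(C)C)cc1C)(C)CCOCc2ccc(OC)cc2 | intermediate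
12 | (3S)-3-methyl-3-{2-methyl-4-[(triisopropylsilyl)oxy]phenoxy}pent-4-yn-1-ol | C#C[C@](Oc1ccc(O[Si](C(C)C)(C(C)C)C(C)C)cc1C)(C)CCO | intermediate
13 | (3S)-3-methyl-3-{2-methyl-4-[(triisopropylsilyl)oxy]phenoxy}pent-4-yn-1-yl tosylate | C#C[C@](Oc1ccc(O[Si](C(C)C)(C(C)C)C(C)C)cc1C)(C)CCOS(=O)(=O)c2ccc(C)cc2 | intermediate
14 | 2-{(2S)-2,8-dimethyl-6-[(triisopropylsilyl)oxy]-2H-chromen-2-yl}ethyl tosylate | Cc1ccc(S(=O)(=O)OCC[C@@]2(C)C=Cc3cc(O[Si](C(C)C)(C(C)C)C(C)C)cc(C)c3O2)cc1 | intermediate
15 | {[(2S)-2-(2-iodoethyl)-2,8-dimethyl-2H-chromen-6-yl]oxy}triisopropylsilane | ICC[C@@]1(C)C=Cc2cc(O[Si](C(C)C)(C(C)C)C(C)C)cc(C)c2O1 | intermediate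
16 | ethyl 4-chloro-3-oxobutanoate | CCOC(=O)CC(=O)CCl | starting material
17 | ethyl (3R)-4-chloro-3-hydroxybutanoate | CCOC(=O)C[C@@H](O)CCl | intermediate
18 | ethyl (3R)-3-[(tert-butyldimethylsilyl)oxy]-4-chlorobutanoate | CCOC(=O)C[C@@H](O[Si](C)(C)C(C)(C)C)CCl | intermediate
19 | (3R)-3-[(tert-butyldimethylsilyl)oxy]-4-chlorobutanal | O=CC[C@@H](O[Si](C)(C)C(C)(C)C)CCl | intermediate
20 | tert-butyl{[(2R)-1-chloropent-4-yn-2-yl]oxy}dimethylsilane | C#CC[C@@H](O[Si](C)(C)C(C)(C)C)CCl | intermediate
21 | tert-butyl{[(2R,4E)-1-chloro-5-iodo-4-methylpent-4-en-2-yl]oxy}dimethylsilane | I/C=C(\C)C[C@@H](O[Si](C)(C)C(C)(C)C)CCl | intermediate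
22 | (2R)-2-[(2E)-3-iodo-2-methylprop-2-en-1-yl]oxirane | I/C=C(\C)C[C@@H]1CO1 | intermediate
23 | (phenylsulfanyl)acetic acid | OC(=O)CSc1ccccc1 | starting material
24 | 5-bromo-2-methylpent-2-ene | CC(C)=CCCBr | starting material
25 | 6-methyl-2-(phenylsulfanyl)hept-5-enoic acid (racemic) | CC(C)=CCCC(Sc1ccccc1)C(=O)O | intermediate
26 | (5R)-5-[(2E)-3-iodo-2-methylprop-2-en-1-yl]-3-(4-methylpent-3-en-1-yl)-3-(phenylsulfanyl)oxolan-2-one | CC(C)=CCCC1(Sc2ccccc2)C[C@@H](C/C(C)=C/I)OC1=O | intermediate
27 | (5R)-5-[(2E)-3-iodo-2-methylprop-2-en-1-yl]-3-(4-methylpent-3-en-1-yl)-3-(phenylsulfinyl)oxolan-2-one | CC(C)=CCCC1(S(=O)c2ccccc2)C[C@@H](C/C(C)=C/I)OC1=O | intermediate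
28 | (5R)-5-[(2E)-3-iodo-2-methylprop-2-en-1-yl]-3-(4-methylpent-3-en-1-yl)furan-2(5H)-one | CC(C)=CCCC1=C[C@@H](C/C(C)=C/I)OC1=O | intermediate
29 | O-TIPS tuberatolide B | CC(C)=CCCC1=C[C@@H](C/C(C)=C/CC[C@@]2(C)C=Cc3cc(O[Si](C(C)C)(C(C)C)C(C)C)cc(C)c3O2)OC1=O | intermediate
30 | tuberatolide B | CC(C)=CCCC1=C[C@@H](C/C(C)=C/CC[C@@]2(C)C=Cc3cc(O)cc(C)c3O2)OC1=O | target

## Summary

Total steps: 25. Longest linear sequence: 15 (steps 1–13, 24, 25).

Three steps most likely to fail, each with a fallback that changes the approach: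

1. **Step 6 (SNAr of a hindered tertiary propargylic alkoxide on an ortho-methyl aryl fluoride).** Fallback: reverse the bond order. Sonogashira-couple alcohol 6 with 2-bromo-1-iodo-3-methyl-5-(triisopropylsilyloxy)benzene, semi-hydrogenate (Lindlar) to the Z-styrene, and close the pyran by intramolecular Pd-catalysed C–O coupling of the tertiary alcohol. The C–O bond at the stereocentre is still never broken, and steps 6–9 and 12 are bypassed.

2. **Step 12 (Au hydroarylation: 6-endo versus 5-exo selectivity, and possible ionisation of the tertiary propargylic ether eroding ee).** Fallback: set the quaternary centre and the ring together by intramolecular Pd-catalysed asymmetric allylic etherification (Trost ligand) of a phenol-tethered allyl carbonate to the 2-methyl-2-vinylchroman. Then use 9-BBN hydroboration/B-alkyl Suzuki coupling with vinyl iodide 21, build the butenolide after coupling, and dehydrogenate the chroman to the chromene with DDQ.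

3. **Steps 21–23 (epoxide opening by the tertiary α-thio dianion, and endo versus exo sulfoxide elimination).** Fallback: build the butenolide by olefination. Convert 22 to the 1,2-diol and then the α-silyloxy aldehyde, run a Z-selective Still–Gennari olefination with bis(2,2,2-trifluoroethyl) 2-phosphono-6-methylhept-5-enoate, and lactonise on desilylation.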